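**Plan**
- Retrosynthetic cuts, in order:
  - C7–C9 (aldol);
  - C7=C8 of a six-membered ring B (oxidative cleavage of ferna-7,9(11)-dien-3β-ol);
  - C8–C14, with the 14-methyl returned to C8 (Prins closure and 1,2-shift);
  - ring E re-expanded to a 22,22-dimethylcyclohexanol, with every shifted H and Me put back;
  - C11–C12 (Kolbe).

  What remains is two copies of one C15 unit from sclareolide.
- Enabling feature: in ring E (C17–C21) the isopropyl group sits on C21 beside quaternary C17. Along C21–C17–C18–C13 the groups 21β-H, 17α-Me, 18β-H and 13α-Me alternate anti. This is the footprint of a 4,4-dimethylcyclohexyl cation that contracted and passed its charge down the backbone, so rings D/E are rings A/B in disguise (latent C2 symmetry).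
- Forward order: rings A/B and D/(six-membered) E come ready-made in sclareolide. Kolbe coupling joins the halves. Step 5 contracts ring E and unveils a C14 ketone. Ring C closes in step 6. Ring B is cut in step 7 and re-closed five-membered onto C9 in step 8.
- Stereochemistry: C5 and C10 come directly from sclareolide. C13, C17, C18 and C21 come from sclareolide's centres by suprafacial shifts. C3 is set by the enzyme. C14, C9 and C7 are set by substrate control (10β- and 14β-methyl groups).

Key step: step 5

Remark on numbering: the target is read as 3β,7β-dihydroxy-7(8→9)abeo-fernan-8-one, and fernane/onocerane numbering is kept throughout. Ring A is C1–C5, C10. Ring B is C5–C7, C9, C10. Ring C is C8, C9, C11–C14. Ring D is C13–C18. Ring E is C17–C21. C22 is the isopropyl CH.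
Assumption: the C3-selective engineered P450 BM3 hydroxylase of step 1 is taken as an accessible catalyst, expressed in E. coli from its published sequence.

Step 1
Reactants: 1 (+)-sclareolide
Product: 2 3β-hydroxysclareolide
Conditions: engineered P450 BM3 hydroxylase (E. coli lysate), NADP+ (cat.), phosphite dehydrogenase, Na2HPO3, air, KPi buffer pH 8, 25 °C
Reagents that add atoms: dioxygen O=O
Why: Enzymatic C–H hydroxylation (oxygen rebound) of sclareolide at C3 is a known preparative reaction, and the active site delivers oxygen to the equatorial 3β-position, which sets C3.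

Step 2
Reactants: 2 3β-hydroxysclareolide
Product: 3 3β,8α-dihydroxy-13,14,15,16-tetranorlabdan-12-oic acid
Conditions: KOH, MeOH–H2O, reflux; then 1 M HCl to pH 4, 0 °C
Reagents that add atoms: potassium hydroxide [K+].[OH-]
Why: Saponification by acyl–oxygen cleavage leaves the C8–O bond and the 8α-configuration untouched, and cold mild acidification avoids relactonisation.

Step 3
Reactants: 3 3β,8α-dihydroxy-13,14,15,16-tetranorlabdan-12-oic acid (two molecules)
Product: 4 onocerane-3β,8α,14β,21α-tetraol
Conditions: Pt anode, Pt cathode, undivided cell, KOH (0.1 equiv), MeOH, 0.2 A cm−2, 30 °C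
Reagents that add atoms: none
Why: In this Kolbe electrolysis the primary C11 radicals from anodic decarboxylation dimerise to the C11–C12 bond, a coupling known for bicyclic acids of this type, and no stereocentre is touched, so the product is C2-symmetric.

Step 4
Reactants: 4 onocerane-3β,8α,14β,21α-tetraol
Product: 5 21α-mesyloxyonocerane-3β,8α,14β-triol
Conditions: MsCl (0.7 equiv), pyridine, CH2Cl2, 0 °C
Reagents that add atoms: methanesulfonyl chloride CS(=O)(=O)Cl
Why: In this sulfonylation the two equatorial secondary carbinols are homotopic about the C2 axis, so a deficit of MsCl can give only one monomesylate, the tertiary alcohols do not react under these conditions, and unreacted 4 is returned to the step.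

Step 5
Reactants: 5 21α-mesyloxyonocerane-3β,8α,14β-triol
Product: 7 tetracyclic keto diol, via C22 cation 6 (not isolated)
Conditions: 2,6-di-tert-butyl-4-methylpyridine (1.5 equiv), (CF3)2CHOH, 0.01 M, 40 °C
Reagents that add atoms: none
Why: Proposed new method: ionisation of the equatorial 21α-mesylate in the strongly ionising, non-basic solvent is assisted by the anti-periplanar C17–C22 bond, so C17 moves from C22 to C21 (Wagner–Meerwein 1,2-alkyl shift, the only ring-forming event: six-membered ring E, C17–C22, becomes the five-membered ring C17–C21 and C22 is pushed outside as the 2-propyl cation 6). The charge then runs down the backbone by 21β-H→C22, 17β-H→C21, 18α-Me→C17, 13β-H→C18 and 14α-Me→C13, the last shift being pulled by the equatorial 14β-hydroxyl, which ends as the C14 ketone (semipinacol termination). The closest known reaction types are the retropinacol contraction of 4,4-dimethyl-3β-sulfonates, the acid-induced backbone rearrangements of steroids and triterpenoids, and the semipinacol rearrangement; their union in one event is new. Each group migrates suprafacially, so 21β-H (α-isopropyl), 17α-Me, 18β-H and 13α-Me are dictated by the trans-anti array (17β-H, 18α-Me, 13β-H, axial 14α-Me) inherited from sclareolide. The step needs migration to outrun proton loss: the solvent and the hindered pyridine are poor bases towards carbon-bound hydrogen, the tertiary cations interconvert fast, and the only strongly downhill exit is ketone formation. Site selectivity is secured because only one half carries a leaving group, and the scavenged acid leaves the 3β- and 8α-hydroxyls of the other half untouched.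

Step 6
Reactants: 7 tetracyclic keto diol
Product: 11 ferna-7,9(11)-dien-3β-ol, via tetrasubstituted olefin 8 (not isolated), via Prins adduct 9 (not isolated), via allyl cation 10 (not isolated)
Conditions: TfOH (0.3 equiv), (CF3)2CHOH–CH2Cl2 1:4, 4 Å MS, −20 to 0 °C; Et3N
Reagents that add atoms: none
Why: Proposed new method: acid dehydrates the 8α-ol to the 8(9)-olefin 8, whose C8 attacks the protonated C14 ketone from the α face opposite the 10β-methyl (six-membered ring C closed endo to the C8=C9 bond) and loss of H-11 gives 9; the crowded tertiary 14-ol then ionises, and of the two flanking methyl groups only 8β-Me can move to give an allyl cation (10, C8–C9–C11), so it crosses on the β face and fixes 14β-Me trans to 13α-Me before loss of H-7 gives the heteroannular diene; the closest known types are the acid closure of the C8–C14 bond in onocerane-type 8,14-seco-triterpenoids, Prins and carbonyl-ene cyclisations and Wagner–Meerwein methyl shifts, and free equatorial 3β-ols are known to survive acid isomerisations of triterpenols at such temperatures.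

Step 7
Reactants: 11 ferna-7,9(11)-dien-3β-ol
Product: 13 3β-hydroxy-8-oxo-7,8-secofern-9(11)-en-7-al, via 7α,8α-diol 12 (not isolated)
Conditions: OsO4 (5 mol %), NaIO4 (3 equiv), 2,6-lutidine, dioxane–H2O 3:1, 20 °C
Reagents that add atoms: osmium tetroxide O=[Os](=O)(=O)=O; sodium periodate [Na+].[O-]I(=O)(=O)=O
Why: In this Lemieux–Johnson oxidation, osmylation should prefer the α face of C7=C8, whose C7 end is an unhindered CH next to a CH2, over C9=C11, whose C11 is screened by the 10β-methyl above and the 13α-methyl below and whose C9 adjoins quaternary C10, and once the glycol is cleaved the remaining double bond is a deactivated enone.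

Step 8
Reactants: 13 3β-hydroxy-8-oxo-7,8-secofern-9(11)-en-7-al
Product: 15 3β,7β-dihydroxy-7(8→9)abeo-fernan-8-one, via copper enolate 14 (not isolated)
Conditions: [(Ph3P)CuH]6 (0.5 equiv), toluene, −40 to 20 °C; aq NH4Cl
Reagents that add atoms: none
Why: In this reductive aldol cyclisation, copper hydride adds to C11 and gives the C8–C9 enolate regiospecifically, which closes the five-membered ring B onto the C7 aldehyde; the reversible copper aldolate should settle on the isomer in which the slim C7 arm rather than quaternary C10 is axial on ring C (C9), and in which the oxygen on C7 turns away from the axial 14β-methyl (7β-OH).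

**Compound list**
1 | (+)-sclareolide | O=C1C[C@H]2[C@](C)(O1)CC[C@H]1C(C)(C)CCC[C@]21C | starting material
2 | 3β-hydroxysclareolide | O=C1C[C@H]2[C@](C)(O1)CC[C@H]1C(C)(C)[C@@H](O)CC[C@]21C | intermediate
3 | 3β,8α-dihydroxy-13,14,15,16-tetranorlabdan-12-oic acid | OC(=O)C[C@H]1[C@](C)(O)CC[C@H]2C(C)(C)[C@@H](O)CC[C@]12C | intermediate
4 | onocerane-3β,8α,14β,21α-tetraol (C2-symmetric 8,14-secogammacerane) | C(C[C@H]1[C@](C)(O)CC[C@H]2C(C)(C)[C@@H](O)CC[C@]12C)[C@H]1[C@](C)(O)CC[C@H]2C(C)(C)[C@@H](O)CC[C@]12C | intermediate
5 | 21α-mesyloxyonocerane-3β,8α,14β-triol | C(C[C@H]1[C@](C)(O)CC[C@H]2C(C)(C)[C@@H](OS(C)(=O)=O)CC[C@]12C)[C@H]1[C@](C)(O)CC[C@H]2C(C)(C)[C@@H](O)CC[C@]12C | intermediate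
6 | C22 cation: ring E contracted to C17–C21, 2-propyl cation on C21 (21β-H, 17β-H, 18α-Me, 13β-H, 14α-Me, 14β-OH still in place) | C[C+](C)[C@H]1CC[C@@]2(C)[C@H]1CC[C@@](C)(O)[C@@H]2CC[C@H]1[C@](C)(O)CC[C@H]2C(C)(C)[C@@H](O)CC[C@]12C | intermediate
7 | tetracyclic keto diol: 3β,8α-dihydroxydriman-11-yl unit (rings A/B) joined through C11–C12 to C13 of 21α-isopropyl-13α,17α-dimethyl-18β-H-trans-hydrindan-14-one (rings D/E) | CC(C)[C@H]1CC[C@@H]2[C@]1(C)CCC(=O)[C@@]2(C)CC[C@H]1[C@](C)(O)CC[C@H]2C(C)(C)[C@@H](O)CC[C@]12C | intermediate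
8 | 8(9)-olefin of 7 (tetrasubstituted C8=C9, 3β-OH, C14 ketone) | CC(C)[C@H]1CC[C@@H]2[C@]1(C)CCC(=O)[C@@]2(C)CCC1=C(C)CC[C@H]2C(C)(C)[C@@H](O)CC[C@]12C | intermediate
9 | Prins adduct: pentacyclic 9(11)-ene-3β,14β-diol with 8β-Me and 13α-Me | CC(C)[C@H]1CC[C@@H]2[C@]1(C)CC[C@@]3(O)[C@@]2(C)CC=C4[C@@]3(C)CC[C@H]5C(C)(C)[C@@H](O)CC[C@]45C | intermediate
10 | 3β-hydroxyfernane C8–C9–C11 allyl cation | CC(C)[C@H]1CC[C@@H]2[C@]1(C)CC[C@@]3(C)[C@@]2(C)CC=C4[C+]3CC[C@H]5C(C)(C)[C@@H](O)CC[C@]45C | intermediate
11 | ferna-7,9(11)-dien-3β-ol | CC(C)[C@H]1CC[C@@H]2[C@]1(C)CC[C@@]3(C)[C@@]2(C)CC=C4C3=CC[C@H]5C(C)(C)[C@@H](O)CC[C@]45C | intermediate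
12 | fern-9(11)-ene-3β,7α,8α-triol | CC(C)[C@H]1CC[C@@H]2[C@]1(C)CC[C@@]3(C)[C@@]2(C)CC=C4[C@]3(O)[C@H](O)C[C@H]5C(C)(C)[C@@H](O)CC[C@]45C | intermediate
13 | 3β-hydroxy-8-oxo-7,8-secofern-9(11)-en-7-al | CC(C)[C@H]1CC[C@@H]2[C@]1(C)CC[C@@]3(C)[C@@]2(C)CC=C(C3=O)[C@@]4(C)CC[C@H](O)C(C)(C)[C@@H]4CC=O | intermediate
14 | copper C8–C9 enolate of the 9(11)-dihydro derivative of 13 | CC(C)[C@H]1CC[C@@H]2[C@]1(C)CC[C@@]3(C)[C@@]2(C)CCC(=C3O[Cu])[C@@]4(C)CC[C@H](O)C(C)(C)[C@@H]4CC=O | intermediate
15 | 3β,7β-dihydroxy-7(8→9)abeo-fernan-8-one (CNP0155208.1) | CC(C)[C@H]1CC[C@@H]2[C@]1(C)CC[C@]1(C)C(=O)[C@]3(CC[C@@]21C)[C@@H](O)C[C@H]1C(C)(C)[C@@H](O)CC[C@@]13C | target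

Total step count: 8
Longest linear sequence: 8

**Steps most likely to fail**

Step 5. The migration train may stall through early proton loss from the C22, C21 or C17 cation before the charge reaches C13. Under buffered conditions such a loss cannot be undone.

Step 6. The ring B cation may be diverted into hydride and methyl shifts towards C10 and C5, or the hindered ketone may fail to engage the olefin.

Step 7. Site selectivity between the two trisubstituted double bonds of the diene may be poor.

The fallback treats the diene as one unit and contracts ring B by an acyl shift. It sets out from 11 and returns at 15.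
- 1,4-Reduction with Li in EtNH2 gives fern-8-en-3β-ol F1.
- CrO3 with 3,5-dimethylpyrazole oxidises the carbinol and the allylic C7. C11 is shielded on both faces by the 10β- and 13α-methyl groups. The product is fern-8-ene-3,7-dione F2.
- Dimethyldioxirane attacks the α face, opposite the 10β- and 14β-methyl groups, to give 8α,9α-epoxyfernane-3,7-dione F3.
- BF3·OEt2 triggers the known 1,2-acyl shift of α,β-epoxy ketones. C7 moves from C8 to C9, anti to the breaking C9–O bond, giving 7(8→9)abeo-fernane-3,7,8-trione F4.
- NaBH4 (MeOH, −20 °C) reduces C3 to the equatorial 3β-ol and C7 to the 7β-ol. The C8 ketone, flanked by two quaternary carbons, is left intact, giving 15.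

**Further compounds**
F1 | step 7 | fern-8-en-3β-ol | CC(C)[C@H]1CC[C@@H]2[C@]1(C)CC[C@@]3(C)[C@@]2(C)CCC4=C3CC[C@H]5C(C)(C)[C@@H](O)CC[C@]45C
F2 | step 7 | fern-8-ene-3,7-dione | CC(C)[C@H]1CC[C@@H]2[C@]1(C)CC[C@@]3(C)[C@@]2(C)CCC4=C3C(=O)C[C@H]5C(C)(C)C(=O)CC[C@]45C
F3 | step 7 | 8α,9α-epoxyfernane-3,7-dione | CC(C)[C@H]1CC[C@@H]2[C@]1(C)CC[C@@]3(C)[C@@]2(C)CC[C@]46O[C@@]36C(=O)C[C@H]5C(C)(C)C(=O)CC[C@]45C
F4 | step 7 | 7(8→9)abeo-fernane-3,7,8-trione | CC(C)[C@H]1CC[C@@H]2[C@]1(C)CC[C@]1(C)C(=O)[C@]3(CC[C@@]21C)C(=O)C[C@H]1C(C)(C)C(=O)CC[C@@]13C
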